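The easy step came first: I gave each run its mean loss rate, the logarithm of the substrate at the start of a window over that at its end, divided by the window. This replaces a curve with one pseudo-first-order constant.

| setting | blue | violet | Thursday's | Monday's |
|---|---|---|---|---|
| substrate | 0.74 M | 1.7 M | 1.1 M | 1.1 M |
| remark | run made earlier | run made earlier |  |  |
| time |  |  | 6.0 h | 12 h |

- blue (time / h: substrate / %, isomer of the product / %, target / %): 0.500: 100, 0, 1; 1.50: 95, 5, 2; 3.00: 90, 0, 9; 4.00: 90, 6, 10; 6.00: 85, 2, 14
- violet (time / h: substrate / %, isomer of the product / %, target / %): 0.500: 100, 0, 2; 1.50: 96, 2, 6; 3.00: 89, 6, 6; 4.00: 81, 2, 11; 6.00: 57, 8, 33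

(readings scatter by 2 percentage points)

* which of these there is most of at the end, counted by the substrate in it, Thursday's (isomer of the product / target / substrate)
* which of these there is most of at the end, counted by the substrate in it, Monday's (isomer of the product / target / substrate)
* final amount of the leader among these, as a percentage of the substrate charged, in Thursday's
* final amount of the leader among these, as a percentage of the substrate charged, in Monday's



Over the whole of each earlier run, and then by apparent order to the new charge, I reckoned:

Blue, [substrate] = 0.74 M: 0.0271 h⁻¹

Violet, [substrate] = 1.7 M: 0.0937 h⁻¹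

Apparent order: 1.49

Thursday's, [substrate] = 1.1 M: 0.0489 h⁻¹

Substrate left in Thursday's: 74.6 %

Thursday's was done. Monday's has the same charge, but this mean would not carry it, since the violet run lost substrate at 0.0388 h⁻¹ up to 3.00 h and faster later.

That was the weak link, so I reforged it. I assumed the rate follows the substrate already converted. At 6.0 h, by my reckoning, Monday's had converted 0.280 M, and the violet run's reading at 4.00 h stood a little further on, with 0.323 M. I therefore borrowed the violet run's late mean loss rate 0.176 h⁻¹ for Monday's second stretch:

Substrate left in Monday's: 26.0 %

Target in Monday's, by the violet run's last reading of target against isomer of the product: 59.6 %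

So I committed to target leading Monday's, and to substrate leading Thursday's.

The forecast gave substrate at 76 % for Thursday's and target at 55 % for Monday's, “though this is uncertain”, which is lower than my Monday's figure.

Thursday's gave substrate at 78.6 %. Monday's gave target at 66.9 %.

    substrate → decomposition product (k = 8.20 × 10⁻⁶ min⁻¹)
    substrate → target (k = 4.80 × 10⁻⁴ min⁻¹)
    substrate + 2 target → 3 target (k = 0.0180 M⁻² min⁻¹)
    target ⇌ isomer of the product (K = 0.250, k = 0.00960 min⁻¹)

Monday's substrate fell from 78.6 % at 6.00 h to 16.9 % at 12.0 h, a mean loss rate of 0.256 h⁻¹, faster than the borrowed 0.176 h⁻¹. The neighbouring flask is Monday's read at 20 h. Holding 0.256 h⁻¹ for the further 8.00 h gives 2.18 % substrate. Its window's mean loss rate came to 0.816 h⁻¹, and that flask held 0.025 % substrate beside 79.6 % target.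

Readings and results were generated by integration for an exercise, and the scatter is random.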